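**Retrosynthetic overview**

1. Last bonds: the aryl ester C–O (Pd alkoxycarbonylation of the C5 alcohol with silyl-protected 4-iodophenol and CO) and the oxirane (epoxidation of the cyclopentene directed by the C7 hydroxyl).
2. anti-1,3-Diol ⇒ β-hydroxy ketone (directed reduction) ⇒ β-methyl cycloheptenone (β-borylation/oxidation sets the tertiary carbinol) ⇒ saturated ketone (dehydrogenation).
3. Cyclopentene ⇒ ring-closing metathesis of a trans-3-methallyl-4-vinylcycloheptanone.
4. Cycloheptanone ⇒ one-carbon ring expansion of a 1-(2-methylprop-1-enyl)cyclohexanol: the more substituted ring carbon shifts 1,2 onto the alkene carbon, which enters the ring carrying the isopropyl group.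
5. Cyclohexanone ⇒ vinyl/methallyl three-component coupling on (S)-5-methylcyclohexenone ⇒ crotonaldehyde + methyl acetoacetate. Ring order: cyclohexane → cycloheptane (expansion) → cyclopentene → oxirane.

Assumption: azulene locants are used for the bicyclic compounds (C1/C2 = alkene or epoxide carbons, C4 = isopropyl carbon, C5 = ester carbon, C7 = carbinol carbon); the two commercial Grignard solutions and CO are counted as starting materials.

**Route**

Step 1
Reactants: 1 (E)-but-2-enal; 2 methyl 3-oxobutanoate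
Product: 5 (5S)-5-methylcyclohex-2-en-1-one, via Michael adduct 3 (not isolated), via cyclic keto ester 4 (not isolated)
Conditions: (R)-2-{bis[3,5-bis(trifluoromethyl)phenyl](trimethylsilyloxy)methyl}pyrrolidine (10 mol%), PhCO2H (10 mol%), neat, 0 °C → rt; then TsOH·H2O (20 mol%), PhMe, 80 °C; then LiCl (2 eq), DMSO/H2O, 130 °C
Reagents that add atoms: none
Why: Iminium-catalysed Michael addition (diarylprolinol silyl ether) sets the methyl-bearing stereocentre by attack on the enal face left open by the catalyst's aryl groups, the methyl ketone then closes by acid-catalysed aldol condensation and the ester is removed by Krapcho decarbomethoxylation (organocatalytic Robinson-type annulation).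

Step 2
Reactants: 5 (5S)-5-methylcyclohex-2-en-1-one; 6 ethenylmagnesium bromide; 7 3-bromo-2-methylprop-1-ene
Product: 9 (2R,3R,5S)-3-ethenyl-5-methyl-2-(2-methylprop-2-en-1-yl)cyclohexan-1-one, via magnesium enolate 8 (not isolated)
Conditions: 6 (1.3 eq), CuBr·SMe2 (10 mol%), THF, −78 → −40 °C; then 7 (3 eq), DMPU, −40 → 0 °C
Reagents that add atoms: none
Why: Copper-catalysed 1,4-addition places the vinyl group anti to the C5 methyl (axial attack on the half-chair, trans-3,5) and the regiospecific magnesium enolate is C-alkylated by the allylic bromide anti to the new vinyl group (trans-2,3), a three-component conjugate addition–enolate alkylation.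

Step 3
Reactants: 9 (2R,3R,5S)-3-ethenyl-5-methyl-2-(2-methylprop-2-en-1-yl)cyclohexan-1-one; 10 (2-methylprop-1-en-1-yl)magnesium bromide
Product: 11 (1S,2R,3R,5S)-3-ethenyl-5-methyl-2-(2-methylprop-2-en-1-yl)-1-(2-methylprop-1-en-1-yl)cyclohexan-1-ol
Conditions: anhydrous CeCl3 (1.5 eq), 10 (1.5 eq), THF, −78 → 0 °C; aq. NH4Cl
Reagents that add atoms: none
Why: Organocerium 1,2-addition (Imamoto conditions) avoids enolisation of the α-branched ketone; equatorial attack anti to the axial 5-methyl should give mainly the (1S) carbinol, but this centre becomes the ketone carbon in step 4, so both epimers converge.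

Step 4
Reactants: 11 (1S,2R,3R,5S)-3-ethenyl-5-methyl-2-(2-methylprop-2-en-1-yl)-1-(2-methylprop-1-en-1-yl)cyclohexan-1-ol
Product: 12 (2S,3R,4R,6S)-4-ethenyl-6-methyl-3-(2-methylprop-2-en-1-yl)-2-(propan-2-yl)cycloheptan-1-one
Conditions: 9-mesityl-10-methylacridinium BF4 (5 mol%), 2,4,6-triisopropylthiophenol (20 mol%), DCE (0.05 M), 450 nm LEDs, rt; then DBU (20 mol%), rt
Reagents that add atoms: none
Why: Proposed new method: photo-oxidation of the trialkyl-substituted alkene (the only one within reach of the excited acridinium) gives an alkene radical cation; the ring bond to the more substituted, more electron-rich α-carbon shifts to the less substituted alkene carbon as the carbinol becomes the ketone (a semipinacol 1,2-shift, six → seven, with retention at the migrating carbon), the tertiary radical left at CMe2 takes a hydrogen atom from the thiol to become the isopropyl group, and DBU equilibrates the new α-centre to the all-trans isomer; the closest known chemistry is acridinium/thiol anti-Markovnikov alkene hydrofunctionalisation combined with electrophile- or radical-triggered semipinacol ring expansion of 1-alkenylcycloalkanols.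

Step 5
Reactants: 12 (2S,3R,4R,6S)-4-ethenyl-6-methyl-3-(2-methylprop-2-en-1-yl)-2-(propan-2-yl)cycloheptan-1-one
Product: 13 (3aR,4S,7S,8aS)-2,7-dimethyl-4-(propan-2-yl)-3a,4,6,7,8,8a-hexahydroazulen-5(3H)-one
Conditions: Grubbs II (3 mol%), CH2Cl2 (5 mM), 40 °C
Reagents that add atoms: none
Why: Ring-closing metathesis between the vinyl and 1,1-disubstituted alkenes held trans on adjacent carbons gives the trisubstituted cyclopentene and the trans-fused bicyclo[5.3.0] skeleton with loss of ethene; no stereocentre is touched.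

Step 6
Reactants: 13 (3aR,4S,7S,8aS)-2,7-dimethyl-4-(propan-2-yl)-3a,4,6,7,8,8a-hexahydroazulen-5(3H)-one
Product: 15 (3aR,4S,8aS)-2,7-dimethyl-4-(propan-2-yl)-3a,4,8,8a-tetrahydroazulen-5(3H)-one, via lithium enolate 14 (not isolated)
Conditions: LDA (1.1 eq), THF, −78 °C; then PhS(Cl)=N-t-Bu (1.2 eq), −78 °C
Reagents that add atoms: none
Why: LDA deprotonates the unhindered C6 methylene and not the isopropyl-flanked C4–H, and the enolate is dehydrogenated by the sulfinimidoyl chloride (Mukaiyama dehydrogenation: α-sulfur bond, then syn-elimination) to the β-methyl enone, erasing the methyl stereocentre that has done its relay job.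

Step 7
Reactants: 15 (3aR,4S,8aS)-2,7-dimethyl-4-(propan-2-yl)-3a,4,8,8a-tetrahydroazulen-5(3H)-one
Product: 17 (3aR,4S,7R,8aS)-7-hydroxy-2,7-dimethyl-4-(propan-2-yl)-3a,4,6,7,8,8a-hexahydroazulen-5(3H)-one, via boronate 16 (not isolated)
Conditions: CuCl (5 mol%), (S,S)-QuinoxP* (6 mol%; the antipode if the first run shows the other sense), NaOt-Bu (10 mol%), B2pin2 (1.2 eq), MeOH (2 eq), THF, rt; then NaBO3·4H2O, THF/H2O, rt
Reagents that add atoms: bis(pinacolato)diboron, CC1(C)OB(OC1(C)C)B1OC(C)(C)C(C)(C)O1 (boron of 16); sodium perborate, [Na+].[O-]B1OO1 (oxygen of 17)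
Why: Ligand-controlled conjugate addition of Cu–Bpin to the Re face of C7 (the face of H-3a), then stereoretentive perborate oxidation of the C–B bond, gives the tertiary alcohol (asymmetric β-borylation/oxidation); only the enone reacts, the ring alkene does not.

Step 8
Reactants: 17 (3aR,4S,7R,8aS)-7-hydroxy-2,7-dimethyl-4-(propan-2-yl)-3a,4,6,7,8,8a-hexahydroazulen-5(3H)-one
Product: 18 (3aR,4S,5S,7R,8aS)-2,7-dimethyl-4-(propan-2-yl)-3,3a,4,5,6,7,8,8a-octahydroazulene-5,7-diol
Conditions: Me4NBH(OAc)3 (5 eq), MeCN/AcOH 1:1, −30 °C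
Reagents that add atoms: none
Why: Evans–Saksena reduction: the triacetoxyborohydride exchanges onto the C7 hydroxyl and delivers hydride within the complex to the same face of the ketone, giving the 1,3-anti diol (5S).

Step 9
Reactants: 19 4-iodophenol
Product: 20 tert-butyl(4-iodophenoxy)dimethylsilane
Conditions: TBSCl (1.1 eq), imidazole (2 eq), DMF, rt
Reagents that add atoms: tert-butyldimethylsilyl chloride, CC(C)(C)[Si](C)(C)Cl
Why: Imidazole-mediated O-silylation of the phenol, so that it cannot act as the nucleophile in the carbonylation.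

Step 10
Reactants: 18 (3aR,4S,5S,7R,8aS)-2,7-dimethyl-4-(propan-2-yl)-3,3a,4,5,6,7,8,8a-octahydroazulene-5,7-diol; 20 tert-butyl(4-iodophenoxy)dimethylsilane; 21 carbon monoxide
Product: 22 (3aR,4S,5S,7R,8aS)-7-hydroxy-2,7-dimethyl-4-(propan-2-yl)-3,3a,4,5,6,7,8,8a-octahydroazulen-5-yl 4-[(tert-butyldimethylsilyl)oxy]benzoate
Conditions: Pd(OAc)2 (5 mol%), Xantphos (6 mol%), CO (1 atm), Et3N (3 eq), DMAP (20 mol%), PhMe, 80 °C
Reagents that add atoms: none
Why: Palladium-catalysed alkoxycarbonylation (oxidative addition of the aryl iodide, CO insertion, DMAP-assisted acyl transfer) esterifies the secondary C5 hydroxyl, the tertiary C7 hydroxyl being too hindered; no stereocentre is touched.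

Step 11
Reactants: 22 (3aR,4S,5S,7R,8aS)-7-hydroxy-2,7-dimethyl-4-(propan-2-yl)-3,3a,4,5,6,7,8,8a-octahydroazulen-5-yl 4-[(tert-butyldimethylsilyl)oxy]benzoate
Product: 24 (1S,2R,3aR,4S,5S,7R,8aS)-1,2-epoxy-7-hydroxy-2,7-dimethyl-4-(propan-2-yl)decahydroazulen-5-yl 4-hydroxybenzoate, via silyl-protected epoxide 23 (not isolated)
Conditions: VO(acac)2 (5 mol%), t-BuOOH (1.5 eq), CH2Cl2, 0 °C → rt; then TBAF (1.2 eq), AcOH (1.2 eq), THF, 0 °C
Reagents that add atoms: tert-butyl hydroperoxide, CC(C)(C)OO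
Why: Hydroxyl-directed epoxidation: the vanadium alkylperoxide bound to the bishomoallylic C7 hydroxyl delivers oxygen to the alkene face on its own side, setting C1 and C2 syn to that hydroxyl, and buffered fluoride then cleaves only the aryl silyl ether.

**Compound list**

1 | (E)-but-2-enal (crotonaldehyde) | C/C=C/C=O | starting material
2 | methyl 3-oxobutanoate (methyl acetoacetate) | CC(=O)CC(=O)OC | starting material
3 | methyl (3S)-2-acetyl-3-methyl-5-oxopentanoate (C2 epimers) | CC(=O)C(C(=O)OC)[C@@H](C)CC=O | intermediate (not isolated)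
4 | methyl (6S)-6-methyl-2-oxocyclohex-3-ene-1-carboxylate (C1 epimers) | C[C@@H]1C(C(=O)OC)C(=O)C=CC1 | intermediate (not isolated)
5 | (5S)-5-methylcyclohex-2-en-1-one | C[C@@H]1CC(=O)C=CC1 | intermediate
6 | ethenylmagnesium bromide | C=C[Mg]Br | starting material
7 | 3-bromo-2-methylprop-1-ene (methallyl bromide) | CC(=C)CBr | starting material
8 | bromomagnesium (3R,5S)-3-ethenyl-5-methylcyclohex-1-en-1-olate | Br[Mg]OC1=C[C@@H](C=C)C[C@H](C)C1 | intermediate (not isolated)
9 | (2R,3R,5S)-3-ethenyl-5-methyl-2-(2-methylprop-2-en-1-yl)cyclohexan-1-one | O=C1[C@H](CC(C)=C)[C@@H](C=C)C[C@H](C)C1 | intermediate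
10 | (2-methylprop-1-en-1-yl)magnesium bromide | CC(C)=C[Mg]Br | starting material
11 | (1S,2R,3R,5S)-3-ethenyl-5-methyl-2-(2-methylprop-2-en-1-yl)-1-(2-methylprop-1-en-1-yl)cyclohexan-1-ol (expected major C1 epimer) | O[C@]1(C=C(C)C)[C@H](CC(C)=C)[C@@H](C=C)C[C@H](C)C1 | intermediate
12 | (2S,3R,4R,6S)-4-ethenyl-6-methyl-3-(2-methylprop-2-en-1-yl)-2-(propan-2-yl)cycloheptan-1-one | CC(C)[C@H]1[C@H](CC(C)=C)[C@@H](C=C)C[C@H](C)CC1=O | intermediate
13 | (3aR,4S,7S,8aS)-2,7-dimethyl-4-(propan-2-yl)-3a,4,6,7,8,8a-hexahydroazulen-5(3H)-one | CC(C)[C@H]1[C@@H]2CC(C)=C[C@H]2C[C@H](C)CC1=O | intermediate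
14 | lithium (3aR,4S,7S,8aS)-2,7-dimethyl-4-(propan-2-yl)-3,3a,4,7,8,8a-hexahydroazulen-5-olate | CC(C)[C@H]1[C@@H]2CC(C)=C[C@H]2C[C@H](C)C=C1O[Li] | intermediate (not isolated)
15 | (3aR,4S,8aS)-2,7-dimethyl-4-(propan-2-yl)-3a,4,8,8a-tetrahydroazulen-5(3H)-one | CC(C)[C@H]1[C@@H]2CC(C)=C[C@H]2CC(C)=CC1=O | intermediate
16 | (3aR,4S,7S,8aS)-2,7-dimethyl-4-(propan-2-yl)-7-(4,4,5,5-tetramethyl-1,3,2-dioxaborolan-2-yl)-3a,4,6,7,8,8a-hexahydroazulen-5(3H)-one | CC(C)[C@H]1[C@@H]2CC(C)=C[C@H]2C[C@@](C)(B3OC(C)(C)C(C)(C)O3)CC1=O | intermediate (not isolated)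
17 | (3aR,4S,7R,8aS)-7-hydroxy-2,7-dimethyl-4-(propan-2-yl)-3a,4,6,7,8,8a-hexahydroazulen-5(3H)-one | CC(C)[C@H]1[C@@H]2CC(C)=C[C@H]2C[C@@](C)(O)CC1=O | intermediate
18 | (3aR,4S,5S,7R,8aS)-2,7-dimethyl-4-(propan-2-yl)-3,3a,4,5,6,7,8,8a-octahydroazulene-5,7-diol | CC(C)[C@H]1[C@@H]2CC(C)=C[C@H]2C[C@@](C)(O)C[C@@H]1O | intermediate
19 | 4-iodophenol | Oc1ccc(I)cc1 | starting material
20 | tert-butyl(4-iodophenoxy)dimethylsilane | CC(C)(C)[Si](C)(C)Oc1ccc(I)cc1 | intermediate
21 | carbon monoxide | [C-]#[O+] | starting material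
22 | (3aR,4S,5S,7R,8aS)-7-hydroxy-2,7-dimethyl-4-(propan-2-yl)-3,3a,4,5,6,7,8,8a-octahydroazulen-5-yl 4-[(tert-butyldimethylsilyl)oxy]benzoate | CC(C)[C@H]1[C@@H]2CC(C)=C[C@H]2C[C@@](C)(O)C[C@@H]1OC(=O)c1ccc(O[Si](C)(C)C(C)(C)C)cc1 | intermediate
23 | (1S,2R,3aR,4S,5S,7R,8aS)-1,2-epoxy-7-hydroxy-2,7-dimethyl-4-(propan-2-yl)decahydroazulen-5-yl 4-[(tert-butyldimethylsilyl)oxy]benzoate | CC(C)[C@H]1[C@@H]2C[C@@]3(C)O[C@H]3[C@H]2C[C@@](C)(O)C[C@@H]1OC(=O)c1ccc(O[Si](C)(C)C(C)(C)C)cc1 | intermediate (not isolated)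
24 | (1S,2R,3aR,4S,5S,7R,8aS)-1,2-epoxy-7-hydroxy-2,7-dimethyl-4-(propan-2-yl)decahydroazulen-5-yl 4-hydroxybenzoate (CNP0245441.1) | CC(C)[C@H]1[C@@H]2C[C@@]3(C)O[C@H]3[C@H]2C[C@@](C)(O)C[C@@H]1OC(=O)c1ccc(O)cc1 | target

**Step count and risks**

Total: 11 steps. Longest linear sequence: 10 steps (1–8, 10, 11); step 9 is a one-step side branch.

Step 4 is the most likely to fail, because the reaction is new. The radical cation could be trapped by the methallyl alkene, the ring CH2 could migrate instead of the ring CH, or the thiol could add to the vinyl group. The fallback uses known selenium chemistry and runs from ketone 9 back to 12. 2-Methylpropanal, MeSeH and ZnCl2 give 2-methyl-1,1-bis(methylselanyl)propane F1. Cleavage of F1 with n-BuLi (THF, −78 °C) and addition of the α-selanyl alkyllithium to 9 gives the β-hydroxy selenide (2R,3R,5S)-3-ethenyl-5-methyl-2-(2-methylprop-2-en-1-yl)-1-[2-methyl-1-(methylselanyl)propyl]cyclohexan-1-ol F2. Se-methylation (MeI, AgBF4, CH2Cl2) turns selenium into a leaving group, and the semipinacol shift of the more substituted ring carbon gives 12 after DBU equilibration.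

Step 7 is the second risk. The chiral catalyst has to override whatever facial bias the bicyclic enone has while forming a fully substituted carbon, and the β-hydroxy ketone can revert to the enone under base. The fallback runs from enone 15 back to 17 and makes the C–O bond by epoxidation instead. A catalyst-controlled Weitz–Scheffer epoxidation (9-amino-9-deoxy-epi-quinidine TFA salt, aq. H2O2, dioxane) gives (3aR,4S,6R,7R,8aS)-6,7-epoxy-2,7-dimethyl-4-(propan-2-yl)-3a,4,6,7,8,8a-hexahydroazulen-5(3H)-one F3. SmI2 (THF/MeOH, −78 °C) then cleaves only the Cα–O bond and leaves the tertiary hydroxyl of 17.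

Step 11 is the third risk. Delivery from a tertiary bishomoallylic hydroxyl may be weak, and the undirected reaction should prefer the opposite face, anti to C8. The fallback runs from 22 back to 24 and builds the same epoxide by inversion.
- TESOTf/2,6-lutidine gives (3aR,4S,5S,7R,8aS)-2,7-dimethyl-4-(propan-2-yl)-7-[(triethylsilyl)oxy]-3,3a,4,5,6,7,8,8a-octahydroazulen-5-yl 4-[(tert-butyldimethylsilyl)oxy]benzoate F4, which stops the C7 hydroxyl from closing a bromo-ether.
- NBS in aqueous THF puts Br+ on the less hindered face, and water opens the bromonium ion at the tertiary carbon from the other face. This gives the bromohydrin (1R,2R,3aS,4S,5S,7R,8aS)-1-bromo-2-hydroxy-2,7-dimethyl-4-(propan-2-yl)-7-[(triethylsilyl)oxy]decahydroazulen-5-yl 4-[(tert-butyldimethylsilyl)oxy]benzoate F5.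
- K2CO3/MeOH closes the epoxide by backside displacement of bromide and removes the aryl silyl group, giving (1S,2R,3aR,4S,5S,7R,8aS)-1,2-epoxy-2,7-dimethyl-4-(propan-2-yl)-7-[(triethylsilyl)oxy]decahydroazulen-5-yl 4-hydroxybenzoate F6.
- HF·pyridine then frees the C7 hydroxyl to give 24.

**Further compounds**

F1 | step 4 | 2-methyl-1,1-bis(methylselanyl)propane | CC(C)C([Se]C)[Se]C
F2 | step 4 | (2R,3R,5S)-3-ethenyl-5-methyl-2-(2-methylprop-2-en-1-yl)-1-[2-methyl-1-(methylselanyl)propyl]cyclohexan-1-ol (equatorial adduct shown, side-chain epimers) | O[C@]1(C(C(C)C)[Se]C)[C@H](CC(C)=C)[C@@H](C=C)C[C@H](C)C1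
F3 | step 7 | (3aR,4S,6R,7R,8aS)-6,7-epoxy-2,7-dimethyl-4-(propan-2-yl)-3a,4,6,7,8,8a-hexahydroazulen-5(3H)-one | CC(C)[C@H]1[C@@H]2CC(C)=C[C@H]2C[C@@]3(C)O[C@H]3C1=O
F4 | step 11 | (3aR,4S,5S,7R,8aS)-2,7-dimethyl-4-(propan-2-yl)-7-[(triethylsilyl)oxy]-3,3a,4,5,6,7,8,8a-octahydroazulen-5-yl 4-[(tert-butyldimethylsilyl)oxy]benzoate | CC(C)[C@H]1[C@@H]2CC(C)=C[C@H]2C[C@@](C)(O[Si](CC)(CC)CC)C[C@@H]1OC(=O)c1ccc(O[Si](C)(C)C(C)(C)C)cc1
F5 | step 11 | (1R,2R,3aS,4S,5S,7R,8aS)-1-bromo-2-hydroxy-2,7-dimethyl-4-(propan-2-yl)-7-[(triethylsilyl)oxy]decahydroazulen-5-yl 4-[(tert-butyldimethylsilyl)oxy]benzoate | CC(C)[C@H]1[C@@H]2C[C@@](C)(O)[C@H](Br)[C@H]2C[C@@](C)(O[Si](CC)(CC)CC)C[C@@H]1OC(=O)c1ccc(O[Si](C)(C)C(C)(C)C)cc1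
F6 | step 11 | (1S,2R,3aR,4S,5S,7R,8aS)-1,2-epoxy-2,7-dimethyl-4-(propan-2-yl)-7-[(triethylsilyl)oxy]decahydroazulen-5-yl 4-hydroxybenzoate | CC(C)[C@H]1[C@@H]2C[C@@]3(C)O[C@H]3[C@H]2C[C@@](C)(O[Si](CC)(CC)CC)C[C@@H]1OC(=O)c1ccc(O)cc1
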